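Ring B of the upper flavan is cut back to an ynone and a 2,3-dioxygenated butadiene. That ring has its two carbon substituents on neighbouring atoms (C2 of ring C at C1', C6 of the lower ring A at C6') and its two oxygens at C3' and C4' on the far side. One [4+2] cycloaddition with aromatisation therefore forms C1'–C2' and C5'–C6' and sets the ketone carbon (future C2) ortho to the biaryl bond without an aryl–aryl coupling. The precursor is an ynone joining C6 of per-benzylated (+)-catechin to a glycidate-derived C3–C4–ring A chain carrying three MOM ethers.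

Key step: step 13

Remark: the target defines no configuration for the C6'–C6 biaryl axis, so the axis is treated as freely rotating and is not controlled.

Step 1
Reactants: 1 (+)-catechin
Product: 2 5,7,3',4'-tetra-O-benzyl-(+)-catechin
Conditions: BnBr (4.4 equiv), K2CO3, DMF, 0 °C → rt
Reagents that add atoms: benzyl bromide BrCc1ccccc1
Why: Williamson etherification in which K2CO3 deprotonates only the four phenols and leaves the secondary C3 alcohol free, and the mild base at room temperature should not epimerise C2.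

Step 2
Reactants: 2 5,7,3',4'-tetra-O-benzyl-(+)-catechin
Product: 3 3,5,7,3',4'-penta-O-benzyl-(+)-catechin
Conditions: NaH, BnBr, Bu4NI (cat.), DMF, 0 °C → rt
Reagents that add atoms: benzyl bromide BrCc1ccccc1
Why: Williamson etherification of the sodium alkoxide of the C3 alcohol, which has no competing acidic site and leaves both stereocentres untouched.

Step 3
Reactants: 3 3,5,7,3',4'-penta-O-benzyl-(+)-catechin
Product: 4 8-bromo-3,5,7,3',4'-penta-O-benzyl-(+)-catechin
Conditions: NBS (1.05 equiv), CH2Cl2, −40 °C → rt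
Reagents that add atoms: N-bromosuccinimide O=C1CCC(=O)N1Br
Why: Electrophilic aromatic bromination, which in 5,7-dibenzyloxyflavans is known to go to C8 (between O1 and the 7-benzyloxy group) in preference to the more crowded C6, so one equivalent should place a blocking bromine at C8.

Step 4
Reactants: 4 8-bromo-3,5,7,3',4'-penta-O-benzyl-(+)-catechin
Product: 5 8-bromo-6-iodo-3,5,7,3',4'-penta-O-benzyl-(+)-catechin
Conditions: NIS (1.2 equiv), CF3CO2H (cat.), CH2Cl2–MeCN, 0 °C → rt, dark
Reagents that add atoms: N-iodosuccinimide O=C1CCC(=O)N1I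
Why: Electrophilic aromatic iodination, for which C6 is the only free position of the phloroglucinol-type ring A once C8 is blocked and should remain far more nucleophilic than the catechol-ether ring B.

Step 5
Reactants: 5 8-bromo-6-iodo-3,5,7,3',4'-penta-O-benzyl-(+)-catechin; 6 ethynyltrimethylsilane
Product: 7 8-bromo-6-[(trimethylsilyl)ethynyl]-3,5,7,3',4'-penta-O-benzyl-(+)-catechin
Conditions: PdCl2(PPh3)2 (cat.), CuI (cat.), Et3N–THF, 50 °C
Reagents that add atoms: none
Why: Sonogashira coupling in which zerovalent palladium should insert into the C–I bond much faster than into the hindered, electron-rich C–Br bond, so only C6 is alkynylated.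

Step 6
Reactants: 7 8-bromo-6-[(trimethylsilyl)ethynyl]-3,5,7,3',4'-penta-O-benzyl-(+)-catechin
Product: 10 6-ethynyl-3,5,7,3',4'-penta-O-benzyl-(+)-catechin, via aryllithium 8 (not isolated), via silylalkyne 9 (not isolated)
Conditions: n-BuLi, THF, −78 °C; MeOH, −78 °C → rt; K2CO3 (cat.), rt
Reagents that add atoms: none
Why: Bromine–lithium exchange at −78 °C should outrun any deprotonation and methanol protonates the aryllithium, after which the methoxide formed cleaves the alkynyl C–Si bond (base-mediated protodesilylation), so the blocking bromine and the silyl cap leave in one flask.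

Step 7
Reactants: 11 phloroglucinol
Product: 12 1,3,5-tris(methoxymethoxy)benzene
Conditions: MOMCl, iPr2NEt, CH2Cl2–DMF, 0 °C → rt
Reagents that add atoms: chloromethyl methyl ether COCCl
Why: O-alkylation of the three phenols by the hard oxocarbenium-type electrophile (MOM protection).

Step 8
Reactants: 12 1,3,5-tris(methoxymethoxy)benzene; 13 methyl (S)-glycidate
Product: 16 methyl (2S)-2-hydroxy-3-[2,4,6-tris(methoxymethoxy)phenyl]propanoate, via aryllithium 14 (not isolated), via arylmagnesium bromide 15 (not isolated)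
Conditions: n-BuLi, THF, 0 °C; MgBr2·OEt2, −78 → 0 °C; CuI (10 mol %), then 13, −40 → −20 °C; H2O
Reagents that add atoms: none
Why: Directed ortho-lithiation between two MOM ethers (all three ring positions are equivalent), transmetalation to magnesium and CuI-catalysed SN2 opening of the epoxide at its unsubstituted CH2, which should spare the ester at low temperature and carries the (S) centre over unchanged because no bond to it is broken.

Step 9
Reactants: 16 methyl (2S)-2-hydroxy-3-[2,4,6-tris(methoxymethoxy)phenyl]propanoate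
Product: 17 methyl (2S)-2-(benzyloxy)-3-[2,4,6-tris(methoxymethoxy)phenyl]propanoate
Conditions: BnBr, Ag2O, CH2Cl2, rt, dark
Reagents that add atoms: benzyl bromide BrCc1ccccc1
Why: Ag2O-mediated benzylation (Purdie-type alkylation) proceeds without a strong base, so the α-hydroxy ester should not enolise and the C2 configuration is kept.

Step 10
Reactants: 17 methyl (2S)-2-(benzyloxy)-3-[2,4,6-tris(methoxymethoxy)phenyl]propanoate
Product: 18 (2S)-2-(benzyloxy)-N-methoxy-N-methyl-3-[2,4,6-tris(methoxymethoxy)phenyl]propanamide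
Conditions: MeNH(OMe)·HCl, iPrMgCl, THF, −20 → 0 °C; H2O
Reagents that add atoms: N,O-dimethylhydroxylamine hydrochloride CNOC.Cl
Why: Weinreb amide formation by aminolysis of the ester with the chloromagnesium amide of MeNH(OMe), a low-temperature process that is known to leave α-alkoxy stereocentres intact.

Step 11
Reactants: 19 2,3-butanedione
Product: 20 2,3-bis(tert-butyldimethylsilyloxy)buta-1,3-diene
Conditions: TBSOTf, Et3N, CH2Cl2, 0 °C → rt
Reagents that add atoms: tert-butyldimethylsilyl trifluoromethanesulfonate CC(C)(C)[Si](C)(C)OS(=O)(=O)C(F)(F)F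
Why: Double silyl enol ether formation by soft enolisation of both methyl ketones with the silyl triflate and the amine base.

Step 12
Reactants: 10 6-ethynyl-3,5,7,3',4'-penta-O-benzyl-(+)-catechin; 18 (2S)-2-(benzyloxy)-N-methoxy-N-methyl-3-[2,4,6-tris(methoxymethoxy)phenyl]propanamide
Product: 22 (4S)-4-(benzyloxy)-1-[3,5,7,3',4'-penta-O-benzyl-(+)-catechin-6-yl]-5-[2,4,6-tris(methoxymethoxy)phenyl]pent-1-yn-3-one, via lithium acetylide 21 (not isolated)
Conditions: n-BuLi, THF, −78 °C; then 18, −78 → 0 °C; H2O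
Reagents that add atoms: none
Why: Weinreb ketone synthesis in which the lithium acetylide adds once to the amide and the five-membered metal chelate holds until work-up, so over-addition is blocked and the α-benzyloxy centre should not epimerise at low temperature.

Step 13
Reactants: 22 (4S)-4-(benzyloxy)-1-[3,5,7,3',4'-penta-O-benzyl-(+)-catechin-6-yl]-5-[2,4,6-tris(methoxymethoxy)phenyl]pent-1-yn-3-one; 20 2,3-bis(tert-butyldimethylsilyloxy)buta-1,3-diene
Product: 24 (2S)-2-(benzyloxy)-1-[4,5-bis(tert-butyldimethylsilyloxy)-2-(3,5,7,3',4'-penta-O-benzyl-(+)-catechin-6-yl)phenyl]-3-[2,4,6-tris(methoxymethoxy)phenyl]propan-1-one, via cyclohexa-1,4-diene adduct 23 (not isolated)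
Conditions: 20 (4 equiv), toluene, 130 °C (sealed tube); then DDQ (1.1 equiv), 0 °C
Reagents that add atoms: none
Why: The electron-rich diene, reacting through its s-cis conformer, should add suprafacially across the ynone triple bond, whose LUMO is lowered by the conjugated carbonyl, in a concerted thermal [4+2] cycloaddition to give the 4,5-bis(silyloxy)cyclohexa-1,4-diene 23, from which DDQ removes a hydride and then a proton from the two ring CH2 groups so that the ring aromatises with both silyl ethers in place. The closest known reaction type is the Diels–Alder addition of 2,3-bis(silyloxy)buta-1,3-dienes to acetylenic carbonyl compounds followed by dehydrogenation to catechol ethers. Ring B, a six-membered carbocycle, is closed in the cycloaddition itself by simultaneous formation of C1'–C2' and C5'–C6' between the diene termini and the two alkyne carbons, which puts the ketone carbon (future C2) and C6 of the lower ring A on adjacent ring atoms. No stereocentre is created, and the existing ones lie outside the reacting π systems in a neutral aprotic medium, so the α-benzyloxy centre should be kept. No regiochemical control is needed because the diene has a twofold axis and both orientations give the same adduct; the selectivity required is chemoselectivity, which an excess of diene in dry, acid-free toluene (cycloaddition ahead of diene hydrolysis) and close to one equivalent of DDQ at 0 °C (dehydrogenation of the cyclohexadiene ahead of oxidation at the benzylic C4 of the lower flavan) should secure.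

Step 14
Reactants: 24 (2S)-2-(benzyloxy)-1-[4,5-bis(tert-butyldimethylsilyloxy)-2-(3,5,7,3',4'-penta-O-benzyl-(+)-catechin-6-yl)phenyl]-3-[2,4,6-tris(methoxymethoxy)phenyl]propan-1-one
Product: 25 (3S)-3-(benzyloxy)-2-[4,5-dihydroxy-2-(3,5,7,3',4'-penta-O-benzyl-(+)-catechin-6-yl)phenyl]chromane-2,5,7-triol (cyclic hemiketal; both C2 epimers)
Conditions: HCl (3 M), MeOH–THF, 45 °C; then H2O
Reagents that add atoms: none
Why: Acid-catalysed methanolysis of the three MOM acetals and the two aryl silyl ethers, after which one of the two equivalent ortho phenols should add to the ketone to close the six-membered cyclic hemiketal, while the benzyl ethers and the C3 centre are not involved.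

Step 15
Reactants: 25 (3S)-3-(benzyloxy)-2-[4,5-dihydroxy-2-(3,5,7,3',4'-penta-O-benzyl-(+)-catechin-6-yl)phenyl]chromane-2,5,7-triol
Product: 26 (2R,3S)-3-(benzyloxy)-2-[4,5-dihydroxy-2-(3,5,7,3',4'-penta-O-benzyl-(+)-catechin-6-yl)phenyl]chromane-5,7-diol
Conditions: Et3SiH, CF3CO2H, CH2Cl2, −20 → 0 °C
Reagents that add atoms: none
Why: Ionic hydrogenation of the cyclic hemiketal, in which CF3CO2H ionises it to the 2-aryl oxocarbenium ion and Et3SiH should deliver hydride along the axial trajectory of the half-chair that has the 3-benzyloxy group pseudoequatorial, so that H-2 ends up cis to that group and the aryl group equatorial and trans to it, which sets C2 as R (2,3-trans).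

Step 16
Reactants: 26 (2R,3S)-3-(benzyloxy)-2-[4,5-dihydroxy-2-(3,5,7,3',4'-penta-O-benzyl-(+)-catechin-6-yl)phenyl]chromane-5,7-diol
Product: 27 (2R,3S)-2-{2-[(2R,3S)-2-(3,4-dihydroxyphenyl)-3,5,7-trihydroxychroman-6-yl]-4,5-dihydroxyphenyl}chromane-3,5,7-triol (target)
Conditions: H2 (1 atm), Pd(OH)2/C, THF–MeOH–H2O, rt
Reagents that add atoms: none
Why: Catalytic hydrogenolysis of the six benzyl ethers over Pd(OH)2 on carbon, under neutral conditions at which the benzylic C2–O1 bonds of flavan-3-ols are known to survive and no stereocentre is touched.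

Compound list
1 | (+)-catechin, (2R,3S)-2-(3,4-dihydroxyphenyl)chromane-3,5,7-triol | Oc1cc(O)c2c(c1)O[C@H](c1ccc(O)c(O)c1)[C@@H](O)C2 | starting material
2 | 5,7,3',4'-tetra-O-benzyl-(+)-catechin, (2R,3S)-5,7-bis(benzyloxy)-2-[3,4-bis(benzyloxy)phenyl]chroman-3-ol | c1c(OCc2ccccc2)cc2c(c1OCc1ccccc1)C[C@H](O)[C@@H](c1ccc(OCc3ccccc3)c(OCc3ccccc3)c1)O2 | intermediate
3 | 3,5,7,3',4'-penta-O-benzyl-(+)-catechin, (2R,3S)-3,5,7-tris(benzyloxy)-2-[3,4-bis(benzyloxy)phenyl]chromane | c1c(OCc2ccccc2)cc2c(c1OCc1ccccc1)C[C@H](OCc1ccccc1)[C@@H](c1ccc(OCc3ccccc3)c(OCc3ccccc3)c1)O2 | intermediate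
4 | 8-bromo-3,5,7,3',4'-penta-O-benzyl-(+)-catechin (2R,3S) | c1c(OCc2ccccc2)c(Br)c2c(c1OCc1ccccc1)C[C@H](OCc1ccccc1)[C@@H](c1ccc(OCc3ccccc3)c(OCc3ccccc3)c1)O2 | intermediate
5 | 8-bromo-6-iodo-3,5,7,3',4'-penta-O-benzyl-(+)-catechin (2R,3S) | Ic1c(OCc2ccccc2)c(Br)c2c(c1OCc1ccccc1)C[C@H](OCc1ccccc1)[C@@H](c1ccc(OCc3ccccc3)c(OCc3ccccc3)c1)O2 | intermediate
6 | ethynyltrimethylsilane | C#C[Si](C)(C)C | starting material
7 | 8-bromo-6-[(trimethylsilyl)ethynyl]-3,5,7,3',4'-penta-O-benzyl-(+)-catechin (2R,3S) | C[Si](C)(C)C#Cc1c(OCc2ccccc2)c(Br)c2c(c1OCc1ccccc1)C[C@H](OCc1ccccc1)[C@@H](c1ccc(OCc3ccccc3)c(OCc3ccccc3)c1)O2 | intermediate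
8 | 8-lithio-6-[(trimethylsilyl)ethynyl]-3,5,7,3',4'-penta-O-benzyl-(+)-catechin (2R,3S) | C[Si](C)(C)C#Cc1c(OCc2ccccc2)c([Li])c2c(c1OCc1ccccc1)C[C@H](OCc1ccccc1)[C@@H](c1ccc(OCc3ccccc3)c(OCc3ccccc3)c1)O2 | intermediate (not isolated)
9 | 6-[(trimethylsilyl)ethynyl]-3,5,7,3',4'-penta-O-benzyl-(+)-catechin (2R,3S) | C[Si](C)(C)C#Cc1c(OCc2ccccc2)cc2c(c1OCc1ccccc1)C[C@H](OCc1ccccc1)[C@@H](c1ccc(OCc3ccccc3)c(OCc3ccccc3)c1)O2 | intermediate (not isolated)
10 | 6-ethynyl-3,5,7,3',4'-penta-O-benzyl-(+)-catechin, (2R,3S)-3,5,7-tris(benzyloxy)-2-[3,4-bis(benzyloxy)phenyl]-6-ethynylchromane | C#Cc1c(OCc2ccccc2)cc2c(c1OCc1ccccc1)C[C@H](OCc1ccccc1)[C@@H](c1ccc(OCc3ccccc3)c(OCc3ccccc3)c1)O2 | intermediate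
11 | phloroglucinol | Oc1cc(O)cc(O)c1 | starting material
12 | 1,3,5-tris(methoxymethoxy)benzene | COCOc1cc(OCOC)cc(OCOC)c1 | intermediate
13 | methyl (S)-glycidate | COC(=O)[C@@H]1CO1 | starting material
14 | [2,4,6-tris(methoxymethoxy)phenyl]lithium | [Li]c1c(OCOC)cc(OCOC)cc1OCOC | intermediate (not isolated)
15 | [2,4,6-tris(methoxymethoxy)phenyl]magnesium bromide | Br[Mg]c1c(OCOC)cc(OCOC)cc1OCOC | intermediate (not isolated)
16 | methyl (2S)-2-hydroxy-3-[2,4,6-tris(methoxymethoxy)phenyl]propanoate | COC(=O)[C@@H](O)Cc1c(OCOC)cc(OCOC)cc1OCOC | intermediate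
17 | methyl (2S)-2-(benzyloxy)-3-[2,4,6-tris(methoxymethoxy)phenyl]propanoate | COC(=O)[C@@H](OCc1ccccc1)Cc1c(OCOC)cc(OCOC)cc1OCOC | intermediate
18 | (2S)-2-(benzyloxy)-N-methoxy-N-methyl-3-[2,4,6-tris(methoxymethoxy)phenyl]propanamide | CON(C)C(=O)[C@@H](OCc1ccccc1)Cc1c(OCOC)cc(OCOC)cc1OCOC | intermediate
19 | 2,3-butanedione | CC(=O)C(C)=O | starting material
20 | 2,3-bis(tert-butyldimethylsilyloxy)buta-1,3-diene | C=C(O[Si](C)(C)C(C)(C)C)C(=C)O[Si](C)(C)C(C)(C)C | intermediate
21 | lithium acetylide of 10 (2R,3S) | [Li]C#Cc1c(OCc2ccccc2)cc2c(c1OCc1ccccc1)C[C@H](OCc1ccccc1)[C@@H](c1ccc(OCc3ccccc3)c(OCc3ccccc3)c1)O2 | intermediate (not isolated)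
22 | ynone, (4S)-4-(benzyloxy)-1-{(2R,3S)-3,5,7-tris(benzyloxy)-2-[3,4-bis(benzyloxy)phenyl]chroman-6-yl}-5-[2,4,6-tris(methoxymethoxy)phenyl]pent-1-yn-3-one | COCOc1cc(OCOC)c(C[C@H](OCc2ccccc2)C(=O)C#Cc3c(OCc4ccccc4)cc5c(c3OCc3ccccc3)C[C@H](OCc3ccccc3)[C@@H](c3ccc(OCc4ccccc4)c(OCc4ccccc4)c3)O5)c(OCOC)c1 | intermediate
23 | cyclohexa-1,4-diene adduct, 4,5-bis(tert-butyldimethylsilyloxy)cyclohexa-1,4-diene carrying the (2S)-acyl chain at C1 and the lower flavan at C2 | COCOc1cc(OCOC)c(C[C@H](OCc2ccccc2)C(=O)C2=C(c3c(OCc4ccccc4)cc5c(c3OCc3ccccc3)C[C@H](OCc3ccccc3)[C@@H](c3ccc(OCc4ccccc4)c(OCc4ccccc4)c3)O5)CC(O[Si](C)(C)C(C)(C)C)=C(O[Si](C)(C)C(C)(C)C)C2)c(OCOC)c1 | intermediate (not isolated)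
24 | aryl ketone, (2S)-2-(benzyloxy)-1-[4,5-bis(tert-butyldimethylsilyloxy)-2-{(2R,3S)-3,5,7-tris(benzyloxy)-2-[3,4-bis(benzyloxy)phenyl]chroman-6-yl}phenyl]-3-[2,4,6-tris(methoxymethoxy)phenyl]propan-1-one | COCOc1cc(OCOC)c(C[C@H](OCc2ccccc2)C(=O)c2cc(O[Si](C)(C)C(C)(C)C)c(O[Si](C)(C)C(C)(C)C)cc2-c2c(OCc3ccccc3)cc4c(c2OCc2ccccc2)C[C@H](OCc2ccccc2)[C@@H](c2ccc(OCc3ccccc3)c(OCc3ccccc3)c2)O4)c(OCOC)c1 | intermediate
25 | cyclic hemiketal, (3S)-3-(benzyloxy)-2-[4,5-dihydroxy-2-{(2R,3S)-3,5,7-tris(benzyloxy)-2-[3,4-bis(benzyloxy)phenyl]chroman-6-yl}phenyl]chromane-2,5,7-triol, C2 undefined | Oc1cc(O)c2c(c1)OC(O)(c1cc(O)c(O)cc1-c1c(OCc3ccccc3)cc3c(c1OCc1ccccc1)C[C@H](OCc1ccccc1)[C@@H](c1ccc(OCc4ccccc4)c(OCc4ccccc4)c1)O3)[C@@H](OCc1ccccc1)C2 | intermediate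
26 | (2R,3S)-3-(benzyloxy)-2-[4,5-dihydroxy-2-{(2R,3S)-3,5,7-tris(benzyloxy)-2-[3,4-bis(benzyloxy)phenyl]chroman-6-yl}phenyl]chromane-5,7-diol | Oc1cc(O)c2c(c1)O[C@H](c1cc(O)c(O)cc1-c1c(OCc3ccccc3)cc3c(c1OCc1ccccc1)C[C@H](OCc1ccccc1)[C@@H](c1ccc(OCc4ccccc4)c(OCc4ccccc4)c1)O3)[C@@H](OCc1ccccc1)C2 | intermediate
27 | (2R,3S)-2-{2-[(2R,3S)-2-(3,4-dihydroxyphenyl)-3,5,7-trihydroxychroman-6-yl]-4,5-dihydroxyphenyl}chromane-3,5,7-triol | Oc1cc(O)c2c(c1)O[C@H](c1cc(O)c(O)cc1-c1c(O)cc3c(c1O)C[C@H](O)[C@@H](c1ccc(O)c(O)c1)O3)[C@@H](O)C2 | target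

Total step count: 16.
Longest linear sequence: 11 steps (1 → 27 through steps 1–6 and 12–16).

Steps most likely to fail

Step 13. The alkyne terminus carrying the di-ortho-benzyloxy aryl group is hindered and donor-substituted, so the cycloaddition may be outrun by hydrolysis or oligomerisation of the acyclic diene, which must first leave its s-trans ground state. The oxidant may also go on to attack the benzylic C4–H bonds of the lower flavan. The fallback sets out from ynone 22 and comes back at ketone 24. Cyclohexane-1,2-dione would be bis-silylated (TBSOTf, Et3N, CH2Cl2) to the ring-locked s-cis diene 2,3-bis(tert-butyldimethylsilyloxy)cyclohexa-1,3-diene F1. Heating 22 with it (toluene, 110 °C, then 1,2-dichlorobenzene, 180 °C) should give the bicyclo[2.2.2]octa-2,5-diene adduct F2, which loses ethene in a retro-Diels–Alder step (Alder–Rickert sequence) to give 24 without any oxidant.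

Step 15. Hydride delivery to the oxocarbenium ion may show poor facial selectivity, the ion may lose H-3 to an enol ether and so erode the C3 centre, or the benzylic C2–O1 bond may be cleaved by over-reduction. The fallback sets out from ketone 24 and comes back at flavan 26. NaBH4 (MeOH–THF, 0 °C) would reduce the ketone to the carbinol (2S)-2-(benzyloxy)-1-aryl-3-[2,4,6-tris(methoxymethoxy)phenyl]propan-1-ol F3, either epimer being usable. HCl in MeOH–THF at 45 °C would then remove the MOM and silyl groups and ionise the carbinol, which is stabilised by the para oxygen at C4', so that the ortho phenol closes ring C by SN1 attack anti to the neighbouring benzyloxy group. This acid-mediated cyclodehydration is known for 1,3-diarylpropane-1,2-diol derivatives to favour the 2,3-trans flavan.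

Step 4. Iodination at the crowded C6 may lose site selectivity to the catechol-ether ring, or the acid promoter may cause protodeiodination and halogen migration. The fallback sets out from bromide 4 and comes back at alkyne 10. Vilsmeier–Haack formylation (POCl3, DMF, 60 °C), which only the phloroglucinol-type ring should undergo, would give 8-bromo-6-formyl-3,5,7,3',4'-penta-O-benzyl-(+)-catechin F4. Seyferth–Gilbert homologation with dimethyl (1-diazo-2-oxopropyl)phosphonate (K2CO3, MeOH–THF, rt) would give 8-bromo-6-ethynyl-3,5,7,3',4'-penta-O-benzyl-(+)-catechin F5. n-BuLi (2.2 equiv, THF, −78 °C) would convert it into the dilithio species F6 by deprotonation and bromine–lithium exchange, and methanol would protonate both sites to give 10.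

Further compounds
F1 | step 13 | 2,3-bis(tert-butyldimethylsilyloxy)cyclohexa-1,3-diene | C1CC=C(O[Si](C)(C)C(C)(C)C)C(O[Si](C)(C)C(C)(C)C)=C1
F2 | step 13 | bicyclo[2.2.2]octa-2,5-diene adduct of 22 and F1 (2,3-bis(silyloxy); acyl chain at C5, lower flavan at C6; bridgehead epimers) | COCOc1cc(OCOC)c(C[C@H](OCc2ccccc2)C(=O)C2=C(c3c(OCc4ccccc4)cc5c(c3OCc3ccccc3)C[C@H](OCc3ccccc3)[C@@H](c3ccc(OCc4ccccc4)c(OCc4ccccc4)c3)O5)C3CCC2C(O[Si](C)(C)C(C)(C)C)=C3O[Si](C)(C)C(C)(C)C)c(OCOC)c1
F3 | step 15 | (2S)-2-(benzyloxy)-1-[4,5-bis(tert-butyldimethylsilyloxy)-2-{(2R,3S)-3,5,7-tris(benzyloxy)-2-[3,4-bis(benzyloxy)phenyl]chroman-6-yl}phenyl]-3-[2,4,6-tris(methoxymethoxy)phenyl]propan-1-ol (C1 epimers) | COCOc1cc(OCOC)c(C[C@H](OCc2ccccc2)C(O)c2cc(O[Si](C)(C)C(C)(C)C)c(O[Si](C)(C)C(C)(C)C)cc2-c2c(OCc3ccccc3)cc4c(c2OCc2ccccc2)C[C@H](OCc2ccccc2)[C@@H](c2ccc(OCc3ccccc3)c(OCc3ccccc3)c2)O4)c(OCOC)c1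
F4 | step 4 | 8-bromo-6-formyl-3,5,7,3',4'-penta-O-benzyl-(+)-catechin (2R,3S) | O=Cc1c(OCc2ccccc2)c(Br)c2c(c1OCc1ccccc1)C[C@H](OCc1ccccc1)[C@@H](c1ccc(OCc3ccccc3)c(OCc3ccccc3)c1)O2
F5 | step 4 | 8-bromo-6-ethynyl-3,5,7,3',4'-penta-O-benzyl-(+)-catechin (2R,3S) | C#Cc1c(OCc2ccccc2)c(Br)c2c(c1OCc1ccccc1)C[C@H](OCc1ccccc1)[C@@H](c1ccc(OCc3ccccc3)c(OCc3ccccc3)c1)O2
F6 | step 4 | 8-lithio-6-(lithioethynyl)-3,5,7,3',4'-penta-O-benzyl-(+)-catechin (2R,3S) | [Li]C#Cc1c(OCc2ccccc2)c([Li])c2c(c1OCc1ccccc1)C[C@H](OCc1ccccc1)[C@@H](c1ccc(OCc3ccccc3)c(OCc3ccccc3)c1)O2
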